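**Retrosynthetic overview**
- Target ⇐ C4 ketone (Wittig methylenation last); the C8 methyl group ⇐ C8 ketone (methylenation, then α-face hydrogenation).
- Key disconnection C11–aryl: an aryl bromide is joined to the ketone homoenolate released from a ring B-fused cyclopropanol (C8–C9–C11). The aryl carbon and the ketone β-carbon C11 are both normally electrophilic.
- Cyclopropanol ⇐ α-face cyclopropanation of a regiodefined, trans-fused silyl enol ether, which fixes the C9 quaternary centre. The enol ether ⇐ Li/NH3 reduction of a 9-(benzyloxymethyl) Wieland–Miescher-type enone.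
- Ring order: ring A is bought as 2-methylcyclohexane-1,3-dione, ring B is closed by an asymmetric Robinson annulation, and the arene (from 2-methoxyresorcinol) is attached last.

Assumption: atom labels follow the avarane/clerodane numbering of the target. C4 carries the exocyclic methylene, C5 the angular methyl, C8 the secondary methyl, C9 the quaternary carbon, C10 the ring-fusion CH, C11 is the benzylic CH2 and C20 the hydroxymethyl carbon. β is the face of the C5 methyl group; the target is (5S,8S,9S,10R). Ar = 5-(methoxycarbonyl)-3-methoxy-2,4-bis(methoxymethoxy)phenyl; TBS = tert-butyldimethylsilyl.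

**Step 1**
Reactants: 1 2-methoxybenzene-1,3-diol
Product: 2 2-methoxy-1,3-bis(methoxymethoxy)benzene
Conditions: NaH (2.4 equiv), MOMCl (2.4 equiv), DMF, 0 °C → rt
Reagents that add atoms: chloromethyl methyl ether, COCCl
Why: Williamson-type acetal protection of both phenols; the MOM groups later direct lithiation and are removed by acid.

**Step 2**
Reactants: 2 2-methoxy-1,3-bis(methoxymethoxy)benzene
Product: 4 methyl 3-methoxy-2,4-bis(methoxymethoxy)benzoate, via aryllithium 3 (not isolated)
Conditions: n-BuLi (1.1 equiv), TMEDA, THF, −78 → 0 °C; cannulate into ClCO2Me (3 equiv), THF, −78 °C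
Reagents that add atoms: methyl chloroformate, COC(=O)Cl
Why: Directed ortho-metalation next to an OMOM group (the other ortho site is blocked by OMe), then acylation by inverse addition to avoid ketone formation.

**Step 3**
Reactants: 4 methyl 3-methoxy-2,4-bis(methoxymethoxy)benzoate
Product: 5 methyl 5-bromo-3-methoxy-2,4-bis(methoxymethoxy)benzoate
Conditions: NBS (1.05 equiv), MeCN, 0 °C → rt
Reagents that add atoms: N-bromosuccinimide, O=C1CCC(=O)N1Br
Why: Electrophilic aromatic bromination at the only position that is ortho and para to the two OMOM donors and meta to the ester.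

**Step 4**
Reactants: 6 3-(benzyloxy)propanal
Product: 7 5-(benzyloxy)pent-1-en-3-ol (racemic)
Conditions: CH2=CHMgBr (1.2 equiv), THF, −78 → 0 °C; aq NH4Cl
Reagents that add atoms: vinylmagnesium bromide, C=C[Mg]Br
Why: Grignard 1,2-addition; the carbinol centre is erased in step 5, so no stereocontrol is needed.

**Step 5**
Reactants: 7 5-(benzyloxy)pent-1-en-3-ol
Product: 8 1-(benzyloxy)pent-4-en-3-one
Conditions: Dess–Martin periodinane (1.2 equiv), CH2Cl2, 0 °C → rt; used at once
Reagents that add atoms: none
Why: Mild Dess–Martin oxidation of the allylic alcohol gives the polymerisation-prone vinyl ketone without acid or base.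

**Step 6**
Reactants: 9 2-methylcyclohexane-1,3-dione; 8 1-(benzyloxy)pent-4-en-3-one
Product: 11 (8aS)-5-[(benzyloxy)methyl]-8a-methyl-3,4,8,8a-tetrahydronaphthalene-1,6(2H,7H)-dione, via triketone 10 (not isolated)
Conditions: Et3N (0.1 equiv), DMF, rt; then L-phenylalanine (1 equiv), (1S)-(+)-10-camphorsulfonic acid (0.5 equiv), 30 → 70 °C (about 90% ee expected)
Reagents that add atoms: none
Why: Robinson annulation (Michael addition, then amino-acid-mediated enamine aldol condensation of the Hajos–Parrish–Eder–Sauer–Wiechert type); the L-amino acid enamine selects one enantiotopic ring carbonyl and sets C5 as S.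

**Step 7**
Reactants: 11 (S)-enedione
Product: 12 C4 ethylene ketal of 11 (1,3-dioxolane on the saturated ring A ketone)
Conditions: ethylene glycol, p-TsOH·H2O (0.3 equiv), 4 Å MS, rt; recrystallise to ≥98% ee
Reagents that add atoms: ethylene glycol, OCCO
Why: Chemoselective ketalisation; the saturated C4 ketone reacts and the hindered, conjugated C8 enone does not, as is standard for Wieland–Miescher ketones.

**Step 8**
Reactants: 12 enone ketal
Product: 15 trans-fused C8 trimethylsilyl enol ether (C8=C9) bearing C20–OTBS (10α-H; C4 dioxolane), via dilithium enolate alkoxide 13 (not isolated), via lithium enolate silyl ether 14 (not isolated)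
Conditions: Li (4.5 equiv), NH3(l)–THF, −78 °C; NH3 evaporated; TBSCl (3 equiv), THF, 0 °C → rt; then TMSCl, Et3N, 0 °C; cold NaHCO3/pentane work-up
Reagents that add atoms: tert-butyldimethylsilyl chloride, CC(C)(C)[Si](C)(C)Cl; chlorotrimethylsilane, C[Si](C)(C)Cl
Why: Dissolving-metal (Stork) enone reduction protonates C10 axially to give the trans ring fusion (10α-H) and a regiodefined C8=C9 enolate. The benzyl ether is cleaved in the same pot to an alkoxide that cannot β-eliminate. TBSCl silylates only the alkoxide (lithium enolates are inert to it in THF without HMPA), and TMSCl then traps the enolate on oxygen.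

**Step 9**
Reactants: 15 silyl enol ether
Product: 17 ring B-fused cyclopropanol (C8–OH β; C11 bridging C8 and C9 on the α face; C20–OTBS β), via trimethylsilyl cyclopropyl ether 16 (not isolated)
Conditions: Et2Zn (4 equiv), CH2I2 (8 equiv), CH2Cl2, 0 °C → rt; aq NaHCO3; crude in MeOH, K2CO3 (0.2 equiv), 0 °C
Reagents that add atoms: diiodomethane, ICI
Why: Simmons–Smith (Furukawa) cyclopropanation of the electron-rich enol ether occurs from the α face, anti to the axial C5 methyl, which fixes the C9 quaternary centre (C11 α, C20 β). Mild methanolysis then removes only the TMS group.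

**Step 10 (key step)**
Reactants: 17 cyclopropanol; 5 methyl 5-bromo-3-methoxy-2,4-bis(methoxymethoxy)benzoate
Product: 18 C8 ketone carrying 9α-CH2Ar and 9β-CH2OTBS (10α-H; C4 dioxolane)
Conditions: Pd(OAc)2 (10 mol%), XPhos (20 mol%), Cs2CO3 (2 equiv), toluene, 80 °C
Reagents that add atoms: none
Why: Palladium-catalysed ring-opening cross-coupling of a cyclopropanol (ketone homoenolate arylation): 5 adds oxidatively to zerovalent palladium, the palladium alkoxide undergoes β-carbon elimination at the less substituted C8–C11 bond, and the resulting palladium homoenolate has no β-hydrogen (C9 is quaternary), so it can only reductively eliminate to the C11–aryl bond. The C9 configuration from step 9 is untouched.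

**Step 11**
Reactants: 18 ketone
Product: 19 C8 exocyclic methylene compound
Conditions: Lombardo reagent (Zn, CH2Br2, TiCl4, THF, pre-aged at 5 °C), CH2Cl2, 0 °C → rt
Reagents that add atoms: dibromomethane, BrCBr
Why: Lombardo–Takai methylenation is non-basic, works on hindered α-quaternary ketones and leaves the aryl ester, the ketal and the silyl and MOM ethers alone.

**Step 12**
Reactants: 19 C8 methylene compound
Product: 21 methyl 2,4-dihydroxy-3-methoxy-5-{[9β-(hydroxymethyl)-5β,8β-dimethyl-4-oxo-trans-decalin-9α-yl]methyl}benzoate, via saturated protected ketal 20 (not isolated)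
Conditions: H2 (1 atm), 10% Pd/C, EtOAc, rt; filter; then 3 M aq HCl, THF–MeOH, 45 °C
Reagents that add atoms: water, O
Why: Heterogeneous hydrogenation delivers hydrogen to C8 from the α face (the β face is blocked by the axial C20 substituent and the C5 methyl), giving the equatorial 8β-methyl (8S). Acid hydrolysis then removes the dioxolane, both MOM ethers and the TBS ether in one operation.

**Step 13**
Reactants: 21 triol ketone
Product: 22 target (CNP0264247.1)
Conditions: Ph3PCH3Br (8 equiv), KOtBu (7.5 equiv), THF, 0 → 60 °C; aq NH4Cl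
Reagents that add atoms: methyltriphenylphosphonium bromide, C[P+](c1ccccc1)(c1ccccc1)c1ccccc1.[Br-]
Why: Wittig methylenation of the neopentyl C4 ketone with excess ylide; the three hydroxyls travel as potassium salts, the ortho/para-oxido benzoate ester is deactivated toward the ylide (as in the methylenation of estrone with its free phenol), and no stereocentre is touched.

**Compound list**
1 | 2-methoxybenzene-1,3-diol | COc1c(O)cccc1O | starting material
2 | 2-methoxy-1,3-bis(methoxymethoxy)benzene | COCOc1cccc(OCOC)c1OC | intermediate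
3 | [3-methoxy-2,4-bis(methoxymethoxy)phenyl]lithium | [Li]c1ccc(OCOC)c(OC)c1OCOC | intermediate
4 | methyl 3-methoxy-2,4-bis(methoxymethoxy)benzoate | COC(=O)c1ccc(OCOC)c(OC)c1OCOC | intermediate
5 | methyl 5-bromo-3-methoxy-2,4-bis(methoxymethoxy)benzoate | COC(=O)c1cc(Br)c(OCOC)c(OC)c1OCOC | intermediate
6 | 3-(benzyloxy)propanal | O=CCCOCc1ccccc1 | starting material
7 | 5-(benzyloxy)pent-1-en-3-ol (racemic) | C=CC(O)CCOCc1ccccc1 | intermediate
8 | 1-(benzyloxy)pent-4-en-3-one | C=CC(=O)CCOCc1ccccc1 | intermediate
9 | 2-methylcyclohexane-1,3-dione | CC1C(=O)CCCC1=O | starting material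
10 | 2-[5-(benzyloxy)-3-oxopentyl]-2-methylcyclohexane-1,3-dione | CC1(CCC(=O)CCOCc2ccccc2)C(=O)CCCC1=O | intermediate
11 | (8aS)-5-[(benzyloxy)methyl]-8a-methyl-3,4,8,8a-tetrahydronaphthalene-1,6(2H,7H)-dione | C[C@]12CCC(=O)C(COCc3ccccc3)=C1CCCC2=O | intermediate
12 | C4 ethylene ketal of 11 (5S) | C[C@]12CCC(=O)C(COCc3ccccc3)=C1CCCC21OCCO1 | intermediate
13 | dilithium C8 enolate / C20 alkoxide, trans-fused (10α-H), C4 dioxolane | C[C@]12CCC(O[Li])=C(CO[Li])[C@@H]1CCCC21OCCO1 | intermediate
14 | lithium C8 enolate with C20–OTBS, trans-fused, C4 dioxolane | C[C@]12CCC(O[Li])=C(CO[Si](C)(C)C(C)(C)C)[C@@H]1CCCC21OCCO1 | intermediate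
15 | C8 trimethylsilyl enol ether (C8=C9) with C20–OTBS, trans-fused (10α-H), C4 dioxolane | C[C@]12CCC(O[Si](C)(C)C)=C(CO[Si](C)(C)C(C)(C)C)[C@@H]1CCCC21OCCO1 | intermediate
16 | 8β-trimethylsilyloxy-8α,9α-methano (cyclopropane) compound, 9β-CH2OTBS, C4 dioxolane | C[C@]12CC[C@@]3(O[Si](C)(C)C)C[C@@]3(CO[Si](C)(C)C(C)(C)C)[C@@H]1CCCC21OCCO1 | intermediate
17 | 8β-hydroxy-8α,9α-methano compound (ring B-fused cyclopropanol), 9β-CH2OTBS, C4 dioxolane | C[C@]12CC[C@@]3(O)C[C@@]3(CO[Si](C)(C)C(C)(C)C)[C@@H]1CCCC21OCCO1 | intermediate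
18 | C8 ketone with 9α-CH2Ar and 9β-CH2OTBS, 10α-H, 5β-CH3, C4 dioxolane | C[C@]12CCC(=O)[C@@](CO[Si](C)(C)C(C)(C)C)(Cc3cc(C(=O)OC)c(OCOC)c(OC)c3OCOC)[C@@H]1CCCC21OCCO1 | intermediate
19 | C8 exocyclic methylene analogue of 18 | C[C@]12CCC(=C)[C@@](CO[Si](C)(C)C(C)(C)C)(Cc3cc(C(=O)OC)c(OCOC)c(OC)c3OCOC)[C@@H]1CCCC21OCCO1 | intermediate
20 | 8β-methyl (8α-H) compound, still carrying dioxolane, TBS and two MOM groups | C[C@]12CC[C@H](C)[C@@](CO[Si](C)(C)C(C)(C)C)(Cc3cc(C(=O)OC)c(OCOC)c(OC)c3OCOC)[C@@H]1CCCC21OCCO1 | intermediate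
21 | methyl 2,4-dihydroxy-3-methoxy-5-{[9β-(hydroxymethyl)-5β,8β-dimethyl-4-oxo-trans-decalin-9α-yl]methyl}benzoate | C[C@]12CC[C@H](C)[C@@](CO)(Cc3cc(C(=O)OC)c(O)c(OC)c3O)[C@@H]1CCCC2=O | intermediate
22 | CNP0264247.1, (5S,8S,9S,10R) | C=C1CCC[C@H]2[C@](CO)(Cc3cc(C(=O)OC)c(O)c(OC)c3O)[C@@H](C)CC[C@]12C | target

**Totals**
Total steps: 13. Longest linear sequence: 10 (steps 4–13); the arene branch (steps 1–3) joins at step 10.

**Steps most likely to fail, with fallbacks**

Step 10. The fused cyclopropanol is hindered, and base-induced opening to the 9-methyl ketone or slow reductive elimination of the neopentyl palladium species could win. The fallback sets out from 17: N-iodosuccinimide in CH2Cl2 at 0 °C opens the cyclopropanol electrophilically to the 9α-iodomethyl ketone F1. Zinc dust with LiCl in THF then gives the alkylzinc iodide (zinc homoenolate) F2, which is coupled with 5 in a Negishi reaction (Pd(OAc)2, SPhos, THF, 50 °C). This comes back to the route at 18.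

Step 8. Debenzylation, enolate formation and the two-stage silylation must all work in one pot. The fallback sets out from 12: Li/NH3 with t-BuOH followed by an NH4Cl quench gives the trans-fused hydroxy ketone F3. TBSCl/imidazole in DMF gives the silyl ether ketone F4, and thermodynamic enol silylation (TMSCl, NaI, Et3N, MeCN) forms the more substituted C8=C9 enol ether. This comes back to the route at 15.

Step 11. The C8 ketone sits next to a fully substituted carbon carrying two CH2X groups and may resist methylenation. The fallback sets out from 18: KHMDS and PhNTf2 (THF, −78 °C; enolisation is only possible toward C7) give the C7–C8 enol triflate F5. Palladium-catalysed methylation with trimethylboroxine (Pd(PPh3)4, K2CO3, dioxane, 90 °C) gives the C7=C8 alkene F6, which already carries the C8 methyl group. Hydrogenation of F6 from the α face under the step 12 conditions comes back to the route at 20.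

**Further compounds**
F1 | step 10 | 9α-(iodomethyl) C8 ketone, 9β-CH2OTBS, C4 dioxolane | C[C@]12CCC(=O)[C@@](CO[Si](C)(C)C(C)(C)C)(CI)[C@@H]1CCCC21OCCO1
F2 | step 10 | alkylzinc iodide (zinc homoenolate) from F1 | C[C@]12CCC(=O)[C@@](CO[Si](C)(C)C(C)(C)C)(C[Zn]I)[C@@H]1CCCC21OCCO1
F3 | step 8 | trans-fused 9α-(hydroxymethyl) C8 ketone (9β-H), C4 dioxolane | C[C@]12CCC(=O)[C@@H](CO)[C@@H]1CCCC21OCCO1
F4 | step 8 | TBS ether of F3 | C[C@]12CCC(=O)[C@@H](CO[Si](C)(C)C(C)(C)C)[C@@H]1CCCC21OCCO1
F5 | step 11 | C7=C8 enol triflate of 18 | C[C@]12CC=C(OS(=O)(=O)C(F)(F)F)[C@@](CO[Si](C)(C)C(C)(C)C)(Cc3cc(C(=O)OC)c(OCOC)c(OC)c3OCOC)[C@@H]1CCCC21OCCO1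
F6 | step 11 | C7=C8 alkene carrying the C8 methyl group | C[C@]12CC=C(C)[C@@](CO[Si](C)(C)C(C)(C)C)(Cc3cc(C(=O)OC)c(OCOC)c(OC)c3OCOC)[C@@H]1CCCC21OCCO1
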